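**Retrosynthetic overview**

1. Names used: dihydrofuran ring 1 = O1/C2/C3 fused to benzo ring B (C2 bears 2,4-dihydroxyphenyl ring A, C3 bears 3,5-dihydroxyphenyl ring C); dihydrofuran ring 2 = O1'/C2'/C3' fused to benzo ring E (C2' sits on C5 of ring B, C3' bears 3,5-dihydroxyphenyl ring D, C6' of ring E carries the E-styryl group with ring F).
2. Target 23 ⇐ fluoride desilylation of 22 ⇐ Heck coupling of ring E bromide 18 with styrene 21 ⇐ two-stage silylation of octaphenol 16 (through pentasilyl ether 17) ⇐ BBr3 ether cleavage with thermodynamic C2/C2' epimerisation of the cis,cis compound 15.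
3. 15 ⇐ twofold enantioselective rhodium carbene C–H insertion of the achiral bis(diazo) compound 14 (from bis-hydrazone 13). Ring 2 closes by the C3'–C2' bond and ring 1 by the C3–C2 bond in the same operation, and all four stereocentres arise here (C3 and C3' by catalyst control, C2 and C2' relayed from them).
4. Enabling feature: in each dihydrofuran ring a diarylmethine carbon (C3' between rings D and E, C3 between rings C and B) is bonded to an O-bound methine (C2' on ring B, C2 on ring A) that is benzylic to a 2,4-dioxygenated ring. This is a diaryl carbene carbon placed 1,5 to a hydridic aryl benzyl ether C–H bond.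
5. 13 ⇐ diketone 12 ⇐ two Mitsunobu etherifications (5 onto the ring B phenol, the ring B benzylic alcohol onto ring E phenol 2) and two additions of Grignard reagent 7 (rings C and D) to the aldehydes on rings B and E. No ring other than the two dihydrofuran rings is built.

Key step: step 9

Assumption: Rh2(R-PTAD)4 is taken to give the R configuration at the carbene-derived carbon in this substrate class; should the sense be opposite, Rh2(S-PTAD)4 is used and nothing else changes.

**Route**

Step 1
Reactants: 1 4-bromo-2,6-dimethoxybenzaldehyde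
Product: 2 4-bromo-2-hydroxy-6-methoxybenzaldehyde
Conditions: BCl3 (1.1 equiv), CH2Cl2, −78 → 0 °C; aqueous work-up
Reagents that add atoms: none
Why: Chelation-controlled ortho-demethylation, in which BCl3 bound between the formyl oxygen and one ortho methoxy oxygen cleaves only that methyl ether and the resulting boron phenoxide chelate shields the second one, so ring E is desymmetrised.

Step 2
Reactants: 3 methyl 4-hydroxy-2-methoxybenzoate
Product: 4 methyl 5-formyl-4-hydroxy-2-methoxybenzoate
Conditions: MgCl2, Et3N, (CH2O)n, MeCN, reflux; 1 M HCl work-up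
Reagents that add atoms: formaldehyde (as paraformaldehyde), C=O
Why: Magnesium-mediated ortho-formylation of a phenol (Casnati–Skattebøl reaction), in which the magnesium phenoxide delivers formaldehyde to the open ortho carbon C5 and not to the site squeezed between the two oxygens, and a second formaldehyde oxidises the hydroxymethyl stage by hydride transfer.

Step 3
Reactants: 4 methyl 5-formyl-4-hydroxy-2-methoxybenzoate; 5 2,4-dimethoxybenzyl alcohol
Product: 6 methyl 4-[(2,4-dimethoxybenzyl)oxy]-5-formyl-2-methoxybenzoate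
Conditions: PPh3, DIAD, THF, 0 °C → rt
Reagents that add atoms: none
Why: Mitsunobu etherification of an acidic salicylaldehyde-type phenol with a primary benzylic alcohol installs ring A together with the CH2 group that becomes C2.

Step 4
Reactants: 6 methyl 4-[(2,4-dimethoxybenzyl)oxy]-5-formyl-2-methoxybenzoate; 7 3,5-dimethoxyphenylmagnesium chloride (THF solution)
Product: 9 racemic diol {2-[(2,4-dimethoxybenzyl)oxy]-5-(hydroxymethyl)-4-methoxyphenyl}(3,5-dimethoxyphenyl)methanol, via hydroxy ester 8 (not isolated)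
Conditions: 7 (1.15 equiv), THF, −78 → −40 °C; then LiAlH4, 0 °C; aq. potassium sodium tartrate work-up
Reagents that add atoms: none
Why: Chemoselective 1,2-addition of the aryl Grignard reagent to the aldehyde at low temperature (the electron-rich ortho-methoxy benzoate is far less electrophilic) followed by LiAlH4 reduction of the ester in the same flask; the carbinol centre is racemic and is erased in step 7.

Step 5
Reactants: 9 racemic diol; 2 4-bromo-2-hydroxy-6-methoxybenzaldehyde
Product: 10 racemic 4-bromo-2-({4-[(2,4-dimethoxybenzyl)oxy]-5-[(3,5-dimethoxyphenyl)(hydroxy)methyl]-2-methoxybenzyl}oxy)-6-methoxybenzaldehyde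
Conditions: PPh3, DIAD (1.05 equiv each), THF, 0 °C → rt
Reagents that add atoms: none
Why: Mitsunobu etherification in which the unhindered primary benzylic alcohol should react well ahead of the hindered secondary diarylcarbinol, with the acidic phenol 2 as pronucleophile; this forms the O1'–C2' ether bond.

Step 6
Reactants: 10 ether aldehyde; 7 3,5-dimethoxyphenylmagnesium chloride (THF solution)
Product: 11 bis-carbinol (4-bromo-2-({4-[(2,4-dimethoxybenzyl)oxy]-5-[(3,5-dimethoxyphenyl)(hydroxy)methyl]-2-methoxybenzyl}oxy)-6-methoxyphenyl)(3,5-dimethoxyphenyl)methanol (mixture of diastereomers)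
Conditions: 7 (2.5 equiv), THF, −78 → 0 °C; aq. NH4Cl
Reagents that add atoms: none
Why: 1,2-Addition of the aryl Grignard reagent to the aldehyde (one equivalent is consumed by the free hydroxyl group, and the aryl bromide does not exchange at this temperature); the carbinol configurations are of no consequence.

Step 7
Reactants: 11 bis-carbinol
Product: 12 diketone [4-bromo-2-({4-[(2,4-dimethoxybenzyl)oxy]-5-(3,5-dimethoxybenzoyl)-2-methoxybenzyl}oxy)-6-methoxyphenyl](3,5-dimethoxyphenyl)methanone
Conditions: Dess–Martin periodinane (3 equiv), pyridine, CH2Cl2, 0 °C → rt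
Reagents that add atoms: none
Why: Dess–Martin oxidation of both diarylcarbinols to the diaryl ketones under buffered conditions that spare the two electron-rich benzyl aryl ethers.

Step 8
Reactants: 12 diketone
Product: 13 bis-hydrazone of 12 (both C=O replaced by C=N–NH2)
Conditions: N2H4·H2O (excess), AcOH (cat.), EtOH, 90 °C, sealed tube
Reagents that add atoms: hydrazine (as hydrate), NN
Why: Acid-catalysed hydrazone formation at both diaryl ketones, driven by excess reagent and heat because the ring E ketone carries two ortho substituents; hydrazone geometry is irrelevant.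

Step 9
Reactants: 13 bis-hydrazone
Product: 15 cis,cis-bis(dihydrobenzofuran) (2S,3R)-5-[(2S,3R)-6-bromo-3-(3,5-dimethoxyphenyl)-4-methoxy-2,3-dihydro-1-benzofuran-2-yl]-2-(2,4-dimethoxyphenyl)-3-(3,5-dimethoxyphenyl)-6-methoxy-2,3-dihydro-1-benzofuran, via bis(diazo) compound 14 (not isolated)
Conditions: activated MnO2, CH2Cl2, 0 °C, filtration through Celite; then slow addition to Rh2(R-PTAD)4 (dirhodium tetrakis[(R)-N-phthaloyl-1-adamantylglycinate], 2 mol %), CH2Cl2, −20 → 0 °C
Reagents that add atoms: none
Why: MnO2 dehydrogenates both hydrazones to the diaryldiazomethanes of 14, and the dirhodium tetracarboxylate turns each into a donor/donor rhodium carbene that inserts into the benzylic C–H bond of the aryloxymethyl ether five atoms away through a hydride-transfer-like three-centre transition state, forming the C3'–C2' bond and the C3–C2 bond. The closest known reaction is the enantioselective dirhodium-catalysed intramolecular C–H insertion of diaryl carbenes, generated from hydrazones with MnO2, into benzyl aryl ether C–H bonds to give cis-2,3-diaryl-2,3-dihydrobenzofurans. Each of the two dihydrofuran rings closes by 1,5-C–H insertion (carbene carbon becomes C3 or C3', ether CH2 becomes C2 or C2'), and no other ring size is within reach. The chiral carboxylate ligands fix the configuration at the carbene-derived carbons C3 and C3' (both R under the stated assumption), and the compact insertion transition state places the two aryl groups cis and so sets C2 and C2' (both S). Because the two remote sites read the same catalyst, the twofold event should raise the enantiomeric purity of the major diastereomer, the minor sense being diverted into separable diastereomers. The step needs site selectivity for the two benzylic O–CH2 groups over the methoxy C–H bonds (one of them ortho to the ring E carbene) and over azine formation: the 2,4-dialkoxyaryl groups on both ether carbons (ring A and ring B) make these C–H bonds the most hydridic in the molecule, donor/donor carbenes are selective enough to ignore the others, and slow addition of 14 keeps the diazo concentration low.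

Step 10
Reactants: 15 cis,cis-bis(dihydrobenzofuran) octamethyl ether
Product: 16 trans,trans-octaphenol (2R,3R)-5-[(2R,3R)-6-bromo-3-(3,5-dihydroxyphenyl)-4-hydroxy-2,3-dihydro-1-benzofuran-2-yl]-2-(2,4-dihydroxyphenyl)-3-(3,5-dihydroxyphenyl)-2,3-dihydro-1-benzofuran-6-ol
Conditions: BBr3 (20 equiv), CH2Cl2, −78 °C → rt; MeOH then aq. NaHCO3 at 0 °C
Reagents that add atoms: none
Why: BBr3 cleaves the eight aryl methyl ethers and should at the same time reversibly ionise the C2–O1 and C2'–O1' bonds, both benzylic to 2,4-dioxygenated rings, so that ring reclosure gives the thermodynamically preferred 2,3-trans rings with C2 and C2' inverted to R and C3 and C3' untouched (acid-mediated cis-to-trans epimerisation of 2-aryl-2,3-dihydrobenzofurans; no arene can reach either cation through a five- or six-membered transition state).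

Step 11
Reactants: 16 trans,trans-octaphenol
Product: 17 pentakis(tert-butyldimethylsilyl) ether of 16 (silyl groups on both hydroxyls of ring C, both hydroxyls of ring D and the 4-hydroxyl of ring A; the 2-hydroxyl of ring A, the 6-hydroxyl of ring B and the 4-hydroxyl of ring E remain free)
Conditions: TBSCl (5.2 equiv), imidazole (11 equiv), DMF, −20 → 0 °C; short silica filtration, used directly
Reagents that add atoms: tert-butyldimethylsilyl chloride, CC(C)(C)[Si](C)(C)Cl
Why: Imidazole-mediated silylation should take place first at the five phenols that carry no ortho carbon substituent, and any material silylated to a lesser or greater extent is carried along because step 12 converges all of it on 18.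

Step 12
Reactants: 17 pentasilyl ether
Product: 18 octakis(tert-butyldimethylsilyl) ether of 16
Conditions: TBSOTf (4.5 equiv), 2,6-lutidine (9 equiv), CH2Cl2, −20 °C → rt
Reagents that add atoms: tert-butyldimethylsilyl trifluoromethanesulfonate, CC(C)(C)[Si](C)(C)OS(=O)(=O)C(F)(F)F
Why: The more electrophilic silyl triflate, buffered by 2,6-lutidine, completes the silylation at the three phenols flanked by an ortho carbon substituent and gives an intermediate that is stable to base and palladium and needs no acidic deprotection once the electron-rich stilbene is in place.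

Step 13
Reactants: 19 2,4-dihydroxybenzaldehyde
Product: 20 2,4-bis(tert-butyldimethylsilyloxy)benzaldehyde
Conditions: TBSCl (2.4 equiv), imidazole, DMF, rt
Reagents that add atoms: tert-butyldimethylsilyl chloride, CC(C)(C)[Si](C)(C)Cl
Why: Standard silylation of both phenols, the chelated ortho hydroxyl included, with imidazole as base.

Step 14
Reactants: 20 2,4-bis(tert-butyldimethylsilyloxy)benzaldehyde
Product: 21 2,4-bis(tert-butyldimethylsilyloxy)styrene
Conditions: Ph3PCH3Br, KN(SiMe3)2, THF, 0 °C; then 20, −78 °C → rt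
Reagents that add atoms: methyltriphenylphosphonium bromide, C[P+](c1ccccc1)(c1ccccc1)c1ccccc1.[Br-]
Why: Wittig methylenation with a preformed ylide free of excess base leaves the aryl silyl ethers intact.

Step 15
Reactants: 18 octakis(silyl) ether bromide; 21 2,4-bis(tert-butyldimethylsilyloxy)styrene
Product: 22 deca(tert-butyldimethylsilyl) ether of the target (E-stilbene)
Conditions: Pd2(dba)3 (2.5 mol %), [HP(t-Bu)3]BF4 (10 mol %), Cy2NMe, 1,4-dioxane, 60 °C
Reagents that add atoms: none
Why: Mizoroki–Heck reaction of the unhindered ring E aryl bromide under zerovalent palladium catalysis, in which syn-carbopalladation at the terminal alkene carbon and syn-β-hydride elimination should give the E-stilbene.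

Step 16
Reactants: 22 deca(silyl) ether
Product: 23 target
Conditions: TBAF/AcOH (1:1, 12 equiv), THF, 0 °C → rt, argon
Reagents that add atoms: none
Why: Buffered fluoride cleavage of the ten aryl silyl ethers under nearly neutral conditions should leave the acid-sensitive stilbene and the two trans-dihydrofuran rings unchanged.

**Compound list**

1 | 4-bromo-2,6-dimethoxybenzaldehyde | COc1cc(Br)cc(OC)c1C=O | starting material
2 | 4-bromo-2-hydroxy-6-methoxybenzaldehyde | COc1cc(Br)cc(O)c1C=O | intermediate
3 | methyl 4-hydroxy-2-methoxybenzoate | COC(=O)c1ccc(O)cc1OC | starting material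
4 | methyl 5-formyl-4-hydroxy-2-methoxybenzoate | COC(=O)c1cc(C=O)c(O)cc1OC | intermediate
5 | 2,4-dimethoxybenzyl alcohol | COc1ccc(CO)c(OC)c1 | starting material
6 | methyl 4-[(2,4-dimethoxybenzyl)oxy]-5-formyl-2-methoxybenzoate | COC(=O)c1cc(C=O)c(OCc2ccc(OC)cc2OC)cc1OC | intermediate
7 | 3,5-dimethoxyphenylmagnesium chloride (THF solution) | COc1cc(OC)cc([Mg]Cl)c1 | starting material
8 | methyl 4-[(2,4-dimethoxybenzyl)oxy]-5-[(3,5-dimethoxyphenyl)(hydroxy)methyl]-2-methoxybenzoate (racemic, not isolated) | COC(=O)c1cc(C(O)c2cc(OC)cc(OC)c2)c(OCc2ccc(OC)cc2OC)cc1OC | intermediate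
9 | {2-[(2,4-dimethoxybenzyl)oxy]-5-(hydroxymethyl)-4-methoxyphenyl}(3,5-dimethoxyphenyl)methanol (racemic) | OCc1cc(C(O)c2cc(OC)cc(OC)c2)c(OCc2ccc(OC)cc2OC)cc1OC | intermediate
10 | 4-bromo-2-({4-[(2,4-dimethoxybenzyl)oxy]-5-[(3,5-dimethoxyphenyl)(hydroxy)methyl]-2-methoxybenzyl}oxy)-6-methoxybenzaldehyde (racemic) | COc1cc(Br)cc(OCc2cc(C(O)c3cc(OC)cc(OC)c3)c(OCc3ccc(OC)cc3OC)cc2OC)c1C=O | intermediate
11 | bis-carbinol from 10 and 7 (mixture of diastereomers) | COc1cc(Br)cc(OCc2cc(C(O)c3cc(OC)cc(OC)c3)c(OCc3ccc(OC)cc3OC)cc2OC)c1C(O)c1cc(OC)cc(OC)c1 | intermediate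
12 | diketone [4-bromo-2-({4-[(2,4-dimethoxybenzyl)oxy]-5-(3,5-dimethoxybenzoyl)-2-methoxybenzyl}oxy)-6-methoxyphenyl](3,5-dimethoxyphenyl)methanone | COc1cc(Br)cc(OCc2cc(C(=O)c3cc(OC)cc(OC)c3)c(OCc3ccc(OC)cc3OC)cc2OC)c1C(=O)c1cc(OC)cc(OC)c1 | intermediate
13 | bis-hydrazone of 12 | COc1cc(Br)cc(OCc2cc(C(=NN)c3cc(OC)cc(OC)c3)c(OCc3ccc(OC)cc3OC)cc2OC)c1C(=NN)c1cc(OC)cc(OC)c1 | intermediate
14 | bis(diazo) compound from 13 (not isolated) | COc1cc(Br)cc(OCc2cc(C(=[N+]=[N-])c3cc(OC)cc(OC)c3)c(OCc3ccc(OC)cc3OC)cc2OC)c1C(=[N+]=[N-])c1cc(OC)cc(OC)c1 | intermediate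
15 | (2S,3R)-5-[(2S,3R)-6-bromo-3-(3,5-dimethoxyphenyl)-4-methoxy-2,3-dihydro-1-benzofuran-2-yl]-2-(2,4-dimethoxyphenyl)-3-(3,5-dimethoxyphenyl)-6-methoxy-2,3-dihydro-1-benzofuran (both rings 2,3-cis) | COc1cc(OC)cc([C@@H]2c3cc([C@H]4Oc5cc(Br)cc(OC)c5[C@H]4c4cc(OC)cc(OC)c4)c(OC)cc3O[C@@H]2c2ccc(OC)cc2OC)c1 | intermediate
16 | (2R,3R)-5-[(2R,3R)-6-bromo-3-(3,5-dihydroxyphenyl)-4-hydroxy-2,3-dihydro-1-benzofuran-2-yl]-2-(2,4-dihydroxyphenyl)-3-(3,5-dihydroxyphenyl)-2,3-dihydro-1-benzofuran-6-ol (both rings 2,3-trans) | Oc1cc(O)cc([C@@H]2c3cc([C@@H]4Oc5cc(Br)cc(O)c5[C@H]4c4cc(O)cc(O)c4)c(O)cc3O[C@H]2c2ccc(O)cc2O)c1 | intermediate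
17 | pentakis(tert-butyldimethylsilyl) ether of 16 (silylated at both hydroxyls of ring C, both hydroxyls of ring D and the 4-hydroxyl of ring A; free at the 2-hydroxyl of ring A, the 6-hydroxyl of ring B and the 4-hydroxyl of ring E) | CC(C)(C)[Si](C)(C)Oc1cc(O[Si](C)(C)C(C)(C)C)cc([C@@H]2c3cc([C@@H]4Oc5cc(Br)cc(O)c5[C@H]4c4cc(O[Si](C)(C)C(C)(C)C)cc(O[Si](C)(C)C(C)(C)C)c4)c(O)cc3O[C@H]2c2ccc(O[Si](C)(C)C(C)(C)C)cc2O)c1 | intermediate
18 | octakis(tert-butyldimethylsilyl) ether of 16 | CC(C)(C)[Si](C)(C)Oc1cc(O[Si](C)(C)C(C)(C)C)cc([C@@H]2c3cc([C@@H]4Oc5cc(Br)cc(O[Si](C)(C)C(C)(C)C)c5[C@H]4c4cc(O[Si](C)(C)C(C)(C)C)cc(O[Si](C)(C)C(C)(C)C)c4)c(O[Si](C)(C)C(C)(C)C)cc3O[C@H]2c2ccc(O[Si](C)(C)C(C)(C)C)cc2O[Si](C)(C)C(C)(C)C)c1 | intermediate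
19 | 2,4-dihydroxybenzaldehyde | O=Cc1ccc(O)cc1O | starting material
20 | 2,4-bis(tert-butyldimethylsilyloxy)benzaldehyde | O=Cc1ccc(O[Si](C)(C)C(C)(C)C)cc1O[Si](C)(C)C(C)(C)C | intermediate
21 | 2,4-bis(tert-butyldimethylsilyloxy)styrene | C=Cc1ccc(O[Si](C)(C)C(C)(C)C)cc1O[Si](C)(C)C(C)(C)C | intermediate
22 | deca(tert-butyldimethylsilyl) ether of the target | CC(C)(C)[Si](C)(C)Oc1cc(O[Si](C)(C)C(C)(C)C)cc([C@@H]2c3cc([C@@H]4Oc5cc(/C=C/c6ccc(O[Si](C)(C)C(C)(C)C)cc6O[Si](C)(C)C(C)(C)C)cc(O[Si](C)(C)C(C)(C)C)c5[C@H]4c4cc(O[Si](C)(C)C(C)(C)C)cc(O[Si](C)(C)C(C)(C)C)c4)c(O[Si](C)(C)C(C)(C)C)cc3O[C@H]2c2ccc(O[Si](C)(C)C(C)(C)C)cc2O[Si](C)(C)C(C)(C)C)c1 | intermediate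
23 | target | Oc1cc(O)cc([C@@H]2c3cc([C@@H]4Oc5cc(/C=C/c6ccc(O)cc6O)cc(O)c5[C@H]4c4cc(O)cc(O)c4)c(O)cc3O[C@H]2c2ccc(O)cc2O)c1 | target

**Step count and risks**

Total step count: 16. Longest linear sequence: 13 steps (steps 2, 3, 4, 5, 6, 7, 8, 9, 10, 11, 12, 15, 16, from compound 3).

Steps most likely to fail:

Step 9. With two diazo groups in one molecule, azine and oligomer formation may compete with insertion, and facial control may be weaker at the carbene flanked by two ortho oxygens on ring E. The fallback closes the rings one after the other, using the same known reaction once per ring. Setting out from diketone 12, hydrazine hydrate in EtOH at 50 °C should condense only with the mono-ortho-substituted ring B ketone to give the ring B mono-hydrazone F1. MnO2 should convert it into the mono-diazo ketone F2, used in solution, and Rh2(R-PTAD)4 should close dihydrofuran ring 1 to the cis-dihydrobenzofuran ketone F3. Forcing condensation (N2H4·H2O, AcOH, n-BuOH, 110 °C) should then give the ring E hydrazone F4 and MnO2 the ring E diazo compound F5. A second insertion, run with whichever of Rh2(R-PTAD)4 and Rh2(S-PTAD)4 delivers the 3'R centre at this site, should close ring 2 and come back to the route at 15.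

Step 10. While ether cleavage and epimerisation run together, the ring-opened benzylic cations may lose the C3 or C3' proton (reversible alkene formation, which would erode the catalyst-set centres), or the C2/C2' equilibration may stay incomplete. The fallback uncouples the two events. Setting out from 15, brief treatment with dilute CF3CO2H in CH2Cl2 at 0 °C, under which 2,4-dialkoxybenzyl aryl ethers ionise reversibly, should give the trans,trans-octamethyl ether F6, which then has the thermodynamic configuration. Demethylation of F6 with BCl3 and n-Bu4NI in CH2Cl2 (−78 → 0 °C), a milder iodide-assisted ether cleavage, comes back to the route at 16.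

Step 8. Condensation may remain incomplete at the di-ortho-substituted ring E ketone, or the acid-labile dialkoxybenzyl ethers may be lost when the conditions are forced. Setting out from 12, thionation with Lawesson's reagent (toluene, 80 °C) should give the bis(thioketone) F7. Diaryl thioketones exchange sulfur for hydrazine at room temperature (N2H4·H2O, THF/EtOH), which comes back to the route at 13.

**Further compounds**

F1 | step 9 | ring B mono-hydrazone of diketone 12 | COc1cc(Br)cc(OCc2cc(C(=NN)c3cc(OC)cc(OC)c3)c(OCc3ccc(OC)cc3OC)cc2OC)c1C(=O)c1cc(OC)cc(OC)c1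
F2 | step 9 | mono-diazo ketone from F1 | COc1cc(Br)cc(OCc2cc(C(=[N+]=[N-])c3cc(OC)cc(OC)c3)c(OCc3ccc(OC)cc3OC)cc2OC)c1C(=O)c1cc(OC)cc(OC)c1
F3 | step 9 | cis-dihydrobenzofuran ketone [4-bromo-2-{[(2S,3R)-2-(2,4-dimethoxyphenyl)-3-(3,5-dimethoxyphenyl)-6-methoxy-2,3-dihydro-1-benzofuran-5-yl]methoxy}-6-methoxyphenyl](3,5-dimethoxyphenyl)methanone | COc1cc(OC)cc([C@@H]2c3cc(COc4cc(Br)cc(OC)c4C(=O)c4cc(OC)cc(OC)c4)c(OC)cc3O[C@@H]2c2ccc(OC)cc2OC)c1
F4 | step 9 | ring E hydrazone of F3 | COc1cc(OC)cc([C@@H]2c3cc(COc4cc(Br)cc(OC)c4C(=NN)c4cc(OC)cc(OC)c4)c(OC)cc3O[C@@H]2c2ccc(OC)cc2OC)c1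
F5 | step 9 | ring E diazo compound from F4 | COc1cc(OC)cc([C@@H]2c3cc(COc4cc(Br)cc(OC)c4C(=[N+]=[N-])c4cc(OC)cc(OC)c4)c(OC)cc3O[C@@H]2c2ccc(OC)cc2OC)c1
F6 | step 10 | trans,trans-octamethyl ether (2R,3R)-5-[(2R,3R)-6-bromo-3-(3,5-dimethoxyphenyl)-4-methoxy-2,3-dihydro-1-benzofuran-2-yl]-2-(2,4-dimethoxyphenyl)-3-(3,5-dimethoxyphenyl)-6-methoxy-2,3-dihydro-1-benzofuran | COc1cc(OC)cc([C@@H]2c3cc([C@@H]4Oc5cc(Br)cc(OC)c5[C@H]4c4cc(OC)cc(OC)c4)c(OC)cc3O[C@H]2c2ccc(OC)cc2OC)c1
F7 | step 8 | bis(thioketone) of 12 | COc1cc(Br)cc(OCc2cc(C(=S)c3cc(OC)cc(OC)c3)c(OCc3ccc(OC)cc3OC)cc2OC)c1C(=S)c1cc(OC)cc(OC)c1
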